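(The numbers in the tables come from a simulation for an exercise, and the scatter is random.)

17.3% of the charge: that is where the ash run stands still, and it is the number to carry.

| setting | birch | ash | Monday's | Wednesday's | Thursday's |
|---|---|---|---|---|---|
| substrate | 0.050 M | 0.20 M | 0.10 M | 0.10 M | 0.10 M |
| temperature | 20 °C | 45 °C | 65 °C | 25 °C | 45 °C |
| remark | run made earlier | run made earlier |  |  |  |
| time |  |  | 15 h | 15 h | 15 h |

| run | time / h | product / % |
|---|---|---|
| birch | 40.0 | 2 |
| birch | 72.0 | 0 |
| birch | 96.0 | 4 |
| birch | 144 | 7 |
| birch | 192 | 13 |
| ash | 10.0 | 10 |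
| ash | 20.0 | 13 |
| ash | 25.0 | 17 |
| ash | 40.0 | 17 |
| ash | 60.0 | 18 |

(scatter of a reading: 1.5 percentage points)

- the best flask by amount of product, in percent of the substrate charged; "all alike" if 1.5 percentage points covers them all (Monday's / Wednesday's / Thursday's / all alike)
- amount of product at the end, in percent of the substrate charged, Monday's
- amount of product at the end, in percent of the substrate charged, Wednesday's
- amount of product at the end, in percent of the substrate charged, Thursday's

- what was read earlier has a scatter of 1.5 percentage points, one standard deviation
- a reading or a percentage of product counts all its forms, free or not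

Follow one substrate molecule. In ash, from 25.0 h on, its chance of being found as product is that mean, so its odds are 0.210: these are the ceiling odds, the product share over the rest of the charge once the share stops moving. You now need to know which flasks reach their ceiling, so take the half-rise time, the time to 8.65%. Ash gets there before 10.0 h and birch after 144 h, so the step from ash down to birch slows things at least 14.4-fold, if you set the charge aside. Now climb the ladder, fastest rung first.

1. Monday's stands more than half as far above ash as birch stands below it. Dividing by the square root of that factor is therefore safe and puts its half-rise below 2.64 h, shorter than 15 h. Monday's should end at its own ceiling.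

2. Thursday's has ash's temperature. At 15 h ash lies between its first two readings, near 11.5%, below the ceiling. Thursday's should still be rising.

3. Wednesday's stands less than half that distance above birch, so on the same scale its half-rise lies beyond the geometric mean of the ash and birch half-rise times. That mean passes 15 h if ash's half-rise is longer than 1.56 h, and I take it to be, since ash at 20.0 h still reads 13%, below the ceiling. I expect next to nothing from Wednesday's.

So Monday's beats Thursday's if its ceiling odds at 65 °C exceed 0.130. The runs don't give those odds, and I leave the winner open.

The forecast does commit, to Monday's: 18% (11% to 33%) for Monday's, which “should reach its limit within 15 h”, 1% for Wednesday's and 11.5% for Thursday's.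

The flasks give 9.96% on Monday's, 0.135% on Wednesday's and 14.1% on Thursday's, so the best is Thursday's.

    substrate ⇌ dormant form (K = 2.50, k = 2.20 × 10⁻⁴ min⁻¹, Ea = 105 kJ mol⁻¹, ΔH = −36.0 kJ mol⁻¹)
    intermediate E ⇌ product (K = 0.560, k = 6.60 × 10⁻⁴ min⁻¹, Ea = 100 kJ mol⁻¹, ΔH = −34.0 kJ mol⁻¹)
    intermediate B → intermediate E (k = 7.10 × 10⁻⁴ min⁻¹, Ea = 109 kJ mol⁻¹)
    intermediate C ⇌ intermediate D (K = 4.80, k = 6.40 × 10⁻⁴ min⁻¹, Ea = 95.0 kJ mol⁻¹, ΔH = −67.0 kJ mol⁻¹)
    intermediate B ⇌ intermediate C (K = 0.370, k = 1.10 × 10⁻⁴ min⁻¹, Ea = 102 kJ mol⁻¹, ΔH = −20.0 kJ mol⁻¹)
    intermediate A ⇌ intermediate B (K = 2.20, k = 2.00 × 10⁻⁴ min⁻¹, Ea = 108 kJ mol⁻¹, ΔH = −29.0 kJ mol⁻¹)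
    crystals ⇌ product, rate k7*(cs7 - [product]) while solid is left; crystals form when [product] > cs7 (solubility = 0.0890 M, k = 0.0180 min⁻¹)
    substrate → intermediate A (k = 0.00110 min⁻¹, Ea = 101 kJ mol⁻¹)
    (constants at 25 °C)

Monday's stops at a ceiling (thermodynamic control): with the way back from product to intermediate E taken away, the same flask gives 100% instead of 9.96%. Its 90.0% of intermediate E against 9.96% of product means odds of 0.111, below the 0.130 it had to beat. Thursday's, read at 2.5 d as a neighbour flask, has reached 19.1% with 80.8% of intermediate E, and its odds of 0.236 stand beside the 0.210 read from ash.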